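**Plan**
- Retrosynthesis: the N-methyl group is taken back to a methyl carbamate, and the C6/C8 methyl ethers to a silyl ether and a phenol. Ring A (C4a–C5–C6–C7–C8–C8a) is then cut at C4a–C5, C5–C6, C7–C8 and C8–C8a into a tetrahydropyridyl diazomethyl ketone and a naphthyl siloxyalkyne, so the hindered C7–C1' biaryl bond is only ever made as an aryl–alkyne bond.
- Enabling feature: ring A carries oxygen at C6 and C8 with the naphthyl at C7 between them, the 2-substituted resorcinol pattern that a vinylketene and an oxygen-polarised alkyne deliver. The nitrogen ring (C1, N2, C3, C4, cis methyls) maps onto a mirror-symmetric cis-2,6-dimethyl-4-piperidone.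
- Forward order: nitrogen ring first (4-methoxypyridine → meso piperidone → enol triflate → methyl enone → diazo ketone). The naphthalene is made separately (Stobbe condensation, ring closure, then ester → ynolate → siloxyalkyne). Ring A closes last and joins the fragments; O-methylation and carbamate reduction finish.
- Stereochemistry: the cis relationship comes from axial conjugate addition to an N-acyl dihydropyridone. The absolute configuration comes from enantiotopic-proton-selective enolisation of the meso ketone by a chiral lithium amide. C1 and C3 are spectators afterwards.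

Key step: step 13

Assumption: the target structure defines C1 (R) and C3 (S) but not the C7–C1' biaryl axis, so the route controls the two stereocentres and accepts the axis as it forms (rotamers or an atropisomer pair).

**Step 1**
Reactants: 1 4-methoxypyridine
Product: 4 methyl 2-methyl-4-oxo-3,4-dihydropyridine-1(2H)-carboxylate (racemic), via N-acylpyridinium chloride 2 (not isolated), via dihydropyridine enol ether 3 (not isolated)
Conditions: ClCO2Me, THF, −23 °C; MeMgBr, −78 °C; then 10% aq HCl, 25 °C
Reagents that add atoms: methyl chloroformate, COC(=O)Cl; methylmagnesium bromide, C[Mg]Br; water, O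
Why: N-acylation activates the pyridine for Grignard addition at C2 (N-acylpyridinium addition, with the 4-methoxy group blocking C4) and acid hydrolysis of the enol ether unmasks the vinylogous amide; the stereocentre forms racemic, which is harmless because the next step gives a meso compound.

**Step 2**
Reactants: 4 methyl 2-methyl-4-oxo-3,4-dihydropyridine-1(2H)-carboxylate
Product: 6 methyl (2R,6S)-2,6-dimethyl-4-oxopiperidine-1-carboxylate (cis, meso), via bromomagnesium enolate 5 (not isolated)
Conditions: MeMgBr, CuBr·SMe2, BF3·OEt2, THF, −78 °C; aq NH4Cl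
Reagents that add atoms: methylmagnesium bromide, C[Mg]Br
Why: Copper-mediated, BF3-assisted conjugate addition to the N-acyl dihydropyridone, in which A(1,3) strain with the carbamate holds the C2 methyl axial and stereoelectronically favoured axial attack at C6 through a chair-like transition state should place the new methyl cis, so both enantiomers of 4 converge on the achiral ketone 6.

**Step 3**
Reactants: 6 methyl (2R,6S)-2,6-dimethyl-4-oxopiperidine-1-carboxylate
Product: 8 methyl (2S,6R)-2,6-dimethyl-4-{[(trifluoromethyl)sulfonyl]oxy}-3,6-dihydro-2H-pyridine-1-carboxylate, via lithium enolate 7 (not isolated)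
Conditions: (R,R)-bis(1-phenylethyl)amine, n-BuLi, LiCl, THF, −78 °C; then 2-[N,N-bis(trifluoromethylsulfonyl)amino]-5-chloropyridine, −78 → 0 °C
Reagents that add atoms: 2-[N,N-bis(trifluoromethylsulfonyl)amino]-5-chloropyridine, FC(F)(F)S(=O)(=O)N(c1ccc(Cl)cn1)S(=O)(=O)C(F)(F)F
Why: Desymmetrisation by enantiotopic-proton-selective deprotonation of a Cs-symmetric cyclic ketone with a C2-symmetric chiral lithium amide in the presence of LiCl, followed by O-sulfonylation of the enolate with the pyridyl triflimide; with the carbamate forcing both methyls axial the ketone resembles the N-acyl azabicyclic ketones for which such bases work well, and by analogy with the sense recalled for 4-substituted cyclohexanones the (R,R)-amide is expected to remove the axial proton at C3 next to the R-configured C2, which decides the absolute configuration of both centres (no new stereocentre is formed, and the (S,S)-amide is equally available should the sense need reversing).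

**Step 4**
Reactants: 8 methyl (2S,6R)-2,6-dimethyl-4-{[(trifluoromethyl)sulfonyl]oxy}-3,6-dihydro-2H-pyridine-1-carboxylate
Product: 10 methyl (2S,6R)-4-acetyl-2,6-dimethyl-3,6-dihydro-2H-pyridine-1-carboxylate, via ethoxy diene 9 (not isolated)
Conditions: tributyl(1-ethoxyvinyl)stannane, Pd(PPh3)4 (5 mol %), LiCl, THF, 65 °C; then 1 M aq HCl, 25 °C
Reagents that add atoms: tributyl(1-ethoxyvinyl)stannane, CCCC[Sn](CCCC)(CCCC)C(=C)OCC; water, O
Why: Stille coupling of a vinyl triflate with an acyl-anion equivalent, then mild hydrolysis of the enol ether to the conjugated methyl ketone; the conditions are non-basic, so the allylic C6 stereocentre should be untouched.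

**Step 5**
Reactants: 10 methyl (2S,6R)-4-acetyl-2,6-dimethyl-3,6-dihydro-2H-pyridine-1-carboxylate
Product: 13 methyl (2S,6R)-4-(2-diazoacetyl)-2,6-dimethyl-3,6-dihydro-2H-pyridine-1-carboxylate, via lithium enolate 11 (not isolated), via trifluoroacetyl ketone 12 (not isolated)
Conditions: LiHMDS, THF, −78 °C; CF3CO2CH2CF3; then MsN3, Et3N, H2O, MeCN, 25 °C
Reagents that add atoms: methanesulfonyl azide, CS(=O)(=O)N=[N+]=[N-]
Why: Detrifluoroacetylative diazo transfer, in which the kinetic cross-conjugated methyl enolate (the γ C–H at the allylic stereocentre should not be touched at −78 °C) is trifluoroacetylated, and diazo transfer with loss of the trifluoroacetyl group gives the α'-diazo enone without exposing the conjugated alkene to diazomethane.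

**Step 6**
Reactants: 14 2-bromo-5-methoxybenzaldehyde; 15 diethyl succinate
Product: 16 (3E)-4-(2-bromo-5-methoxyphenyl)-3-(ethoxycarbonyl)but-3-enoic acid
Conditions: NaOEt, EtOH, reflux; then aq HCl
Reagents that add atoms: none
Why: Stobbe condensation of a non-enolisable aldehyde, whose lactone intermediate opens to the E half-ester with the aryl group cis to the CH2CO2H arm, as the coming ring closure requires.

**Step 7**
Reactants: 16 (3E)-4-(2-bromo-5-methoxyphenyl)-3-(ethoxycarbonyl)but-3-enoic acid
Product: 17 ethyl 4-acetoxy-8-bromo-5-methoxynaphthalene-2-carboxylate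
Conditions: Ac2O, NaOAc, 140 °C
Reagents that add atoms: acetic anhydride, CC(=O)OC(C)=O
Why: The mixed anhydride undergoes intramolecular Friedel–Crafts acylation at the only free ortho position (bromine blocks the other and marks the future coupling carbon), and the naphthol formed on enolisation is acetylated in the same pot.

**Step 8**
Reactants: 17 ethyl 4-acetoxy-8-bromo-5-methoxynaphthalene-2-carboxylate
Product: 19 ethyl 8-bromo-4,5-dimethoxynaphthalene-2-carboxylate, via naphthol 18 (not isolated)
Conditions: K2CO3, EtOH, 25 °C; then MeI, DMF, 40 °C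
Reagents that add atoms: iodomethane, CI
Why: Carbonate-mediated ethanolysis of the aryl acetate (the ethyl ester is degenerate under these conditions) followed by Williamson methylation of the naphtholate.

**Step 9**
Reactants: 19 ethyl 8-bromo-4,5-dimethoxynaphthalene-2-carboxylate
Product: 20 (8-bromo-4,5-dimethoxynaphthalen-2-yl)methanol
Conditions: i-Bu2AlH, CH2Cl2, −78 → 0 °C; Rochelle salt work-up
Reagents that add atoms: none
Why: Hydride reduction of the ester to the primary alcohol with an aluminium hydride that should leave the aryl bromide alone at low temperature.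

**Step 10**
Reactants: 20 (8-bromo-4,5-dimethoxynaphthalen-2-yl)methanol
Product: 22 1-bromo-4,5-dimethoxy-7-methylnaphthalene, via mesylate 21 (not isolated)
Conditions: MsCl, Et3N, CH2Cl2, 0 °C; crude, then LiBEt3H, THF, 0 → 25 °C
Reagents that add atoms: none
Why: Two-stage deoxygenation of a benzylic alcohol by sulfonate activation and SN2 hydride displacement with a trialkylborohydride, which should not reduce the aryl bromide at this temperature.

**Step 11**
Reactants: 22 1-bromo-4,5-dimethoxy-7-methylnaphthalene
Product: 24 methyl 4,5-dimethoxy-7-methylnaphthalene-1-carboxylate, via aryllithium 23 (not isolated)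
Conditions: n-BuLi, THF, −78 °C; then cannulated into ClCO2Me, THF, −78 °C
Reagents that add atoms: methyl chloroformate, COC(=O)Cl
Why: Bromine–lithium exchange followed by acylation of the aryllithium, with inverse addition into excess chloroformate to suppress double addition to the ester.

**Step 12**
Reactants: 24 methyl 4,5-dimethoxy-7-methylnaphthalene-1-carboxylate
Product: 27 [(4,5-dimethoxy-7-methylnaphthalen-1-yl)ethynyloxy]triisopropylsilane, via dibromo enolate 25 (not isolated), via lithium ynolate 26 (not isolated)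
Conditions: CH2Br2, LiTMP, THF, −78 °C; LiHMDS; n-BuLi, −78 → 25 °C; then i-Pr3SiCl, −78 → 0 °C
Reagents that add atoms: dibromomethane, BrCBr; chlorotriisopropylsilane, CC(C)[Si](Cl)(C(C)C)C(C)C
Why: Kowalski ester homologation stopped at the ynolate (addition of LiCHBr2, enolisation, bromine–lithium exchange and 1,2-aryl shift of the carbenoid, a sequence established for 1-naphthoate esters), and the bulky silyl chloride should silylate the ynolate on oxygen.

**Step 13**
Reactants: 13 methyl (2S,6R)-4-(2-diazoacetyl)-2,6-dimethyl-3,6-dihydro-2H-pyridine-1-carboxylate; 27 [(4,5-dimethoxy-7-methylnaphthalen-1-yl)ethynyloxy]triisopropylsilane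
Product: 32 methyl (1R,3S)-7-(4,5-dimethoxy-7-methylnaphthalen-1-yl)-8-hydroxy-1,3-dimethyl-6-[(triisopropylsilyl)oxy]-3,4-dihydroisoquinoline-2(1H)-carboxylate, via vinylketene 28 (not isolated), via alkenylcyclobutenone 29 (not isolated), via dienylketene 30 (not isolated), via cyclohexadienone 31 (not isolated)
Conditions: 27 (1.3 equiv), degassed ClCH2CH2Cl, hν (LEDs, 405 nm), 25 °C; then 80 °C
Reagents that add atoms: none
Why: Excitation of the diazo ketone expels N2 and the alkenyl group migrates to the carbenic carbon (Wolff rearrangement, C4a–C5) to give vinylketene 28; the siloxyalkyne, whose aryl-bearing carbon is the nucleophilic one, then adds to the ketene in a [2+2] cycloaddition (C7–C8 and C5–C6) to give cyclobutenone 29. Heating opens 29 by four-electron electrocyclic ring opening to dienylketene 30, whose six-electron electrocyclisation forms C8–C8a, and dienone 31 tautomerises to the phenol. The closest known reaction type is the Danheiser benzannulation in its photochemical Wolff variant with triisopropylsiloxyalkynes, applied here to an aryl-substituted ynol ether. The one ring formed, benzene ring A, closes in the pericyclic 6π mode onto the only alkene terminus available, so no other ring size can arise. No stereocentre is created, since C1 and C3 lie outside the reacting π system and should pass unchanged under neutral conditions, while the biaryl axis forms uncontrolled. The step needs regioselectivity in the [2+2] event, secured by the oxygen polarisation of 27 matched to the electrophilic ketene carbonyl carbon, and selective excitation, secured by irradiating at 405 nm where the diazo ketone is expected to absorb and the dimethoxynaphthalene is not, with excess 27 to outrun ketene dimerisation.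

**Step 14**
Reactants: 32 methyl (1R,3S)-7-(4,5-dimethoxy-7-methylnaphthalen-1-yl)-8-hydroxy-1,3-dimethyl-6-[(triisopropylsilyl)oxy]-3,4-dihydroisoquinoline-2(1H)-carboxylate
Product: 34 methyl (1R,3S)-7-(4,5-dimethoxy-7-methylnaphthalen-1-yl)-6,8-dimethoxy-1,3-dimethyl-3,4-dihydroisoquinoline-2(1H)-carboxylate, via diol 33 (not isolated)
Conditions: Bu4NF, THF, 0 °C; then K2CO3, MeI, DMF, 40 °C
Reagents that add atoms: iodomethane, CI
Why: Fluoride cleaves the aryl silyl ether (any silyl-migrated isomer converges on the same resorcinol) and Williamson methylation of both phenoxides gives the dimethyl ether, the carbamate nitrogen having no proton to alkylate.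

**Step 15**
Reactants: 34 methyl (1R,3S)-7-(4,5-dimethoxy-7-methylnaphthalen-1-yl)-6,8-dimethoxy-1,3-dimethyl-3,4-dihydroisoquinoline-2(1H)-carboxylate
Product: 35 (1R,3S)-7-(4,5-dimethoxy-7-methylnaphthalen-1-yl)-6,8-dimethoxy-1,2,3-trimethyl-1,2,3,4-tetrahydroisoquinoline (ancistrobrevine A)
Conditions: LiAlH4, THF, reflux; aq NaOH work-up
Reagents that add atoms: none
Why: Hydride reduction of the methyl carbamate to the N-methyl amine, with the carbamate carbon becoming the N-methyl carbon; aryl ethers and both C–H stereocentres should be inert.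

**Compound list**
1 | 4-methoxypyridine | COc1ccncc1 | starting material
2 | 4-methoxy-1-(methoxycarbonyl)pyridinium chloride | COC(=O)[n+]1ccc(OC)cc1.[Cl-] | intermediate
3 | methyl 4-methoxy-2-methyl-2H-pyridine-1-carboxylate (racemic) | COC(=O)N1C=CC(OC)=CC1C | intermediate
4 | methyl 2-methyl-4-oxo-3,4-dihydropyridine-1(2H)-carboxylate (racemic) | CC1CC(=O)C=CN1C(=O)OC | intermediate
5 | bromomagnesium enolate of 6, cis (racemic, one enantiomer drawn) | Br[Mg]OC1=C[C@@H](C)N(C(=O)OC)[C@@H](C)C1 | intermediate
6 | methyl (2R,6S)-2,6-dimethyl-4-oxopiperidine-1-carboxylate (cis, meso) | O=C1C[C@@H](C)N(C(=O)OC)[C@@H](C)C1 | intermediate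
7 | lithium (2S,6R)-1-(methoxycarbonyl)-2,6-dimethyl-3,6-dihydro-2H-pyridin-4-olate | [Li]OC1=C[C@@H](C)N(C(=O)OC)[C@@H](C)C1 | intermediate
8 | methyl (2S,6R)-2,6-dimethyl-4-{[(trifluoromethyl)sulfonyl]oxy}-3,6-dihydro-2H-pyridine-1-carboxylate | FC(F)(F)S(=O)(=O)OC1=C[C@@H](C)N(C(=O)OC)[C@@H](C)C1 | intermediate
9 | methyl (2S,6R)-4-(1-ethoxyethenyl)-2,6-dimethyl-3,6-dihydro-2H-pyridine-1-carboxylate | CCOC(=C)C1=C[C@@H](C)N(C(=O)OC)[C@@H](C)C1 | intermediate
10 | methyl (2S,6R)-4-acetyl-2,6-dimethyl-3,6-dihydro-2H-pyridine-1-carboxylate | CC(=O)C1=C[C@@H](C)N(C(=O)OC)[C@@H](C)C1 | intermediate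
11 | lithium 1-[(2S,6R)-1-(methoxycarbonyl)-2,6-dimethyl-3,6-dihydro-2H-pyridin-4-yl]ethenolate | [Li]OC(=C)C1=C[C@@H](C)N(C(=O)OC)[C@@H](C)C1 | intermediate
12 | methyl (2S,6R)-2,6-dimethyl-4-(4,4,4-trifluoro-3-oxobutanoyl)-3,6-dihydro-2H-pyridine-1-carboxylate | O=C(CC(=O)C(F)(F)F)C1=C[C@@H](C)N(C(=O)OC)[C@@H](C)C1 | intermediate
13 | methyl (2S,6R)-4-(2-diazoacetyl)-2,6-dimethyl-3,6-dihydro-2H-pyridine-1-carboxylate | [N-]=[N+]=CC(=O)C1=C[C@@H](C)N(C(=O)OC)[C@@H](C)C1 | intermediate
14 | 2-bromo-5-methoxybenzaldehyde | COc1ccc(Br)c(C=O)c1 | starting material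
15 | diethyl succinate | CCOC(=O)CCC(=O)OCC | starting material
16 | (3E)-4-(2-bromo-5-methoxyphenyl)-3-(ethoxycarbonyl)but-3-enoic acid | CCOC(=O)/C(CC(=O)O)=C/c1cc(OC)ccc1Br | intermediate
17 | ethyl 4-acetoxy-8-bromo-5-methoxynaphthalene-2-carboxylate | CCOC(=O)c1cc(OC(C)=O)c2c(OC)ccc(Br)c2c1 | intermediate
18 | ethyl 8-bromo-4-hydroxy-5-methoxynaphthalene-2-carboxylate (present as its potassium salt) | CCOC(=O)c1cc(O)c2c(OC)ccc(Br)c2c1 | intermediate
19 | ethyl 8-bromo-4,5-dimethoxynaphthalene-2-carboxylate | CCOC(=O)c1cc(OC)c2c(OC)ccc(Br)c2c1 | intermediate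
20 | (8-bromo-4,5-dimethoxynaphthalen-2-yl)methanol | OCc1cc(OC)c2c(OC)ccc(Br)c2c1 | intermediate
21 | (8-bromo-4,5-dimethoxynaphthalen-2-yl)methyl methanesulfonate | CS(=O)(=O)OCc1cc(OC)c2c(OC)ccc(Br)c2c1 | intermediate
22 | 1-bromo-4,5-dimethoxy-7-methylnaphthalene | Cc1cc(OC)c2c(OC)ccc(Br)c2c1 | intermediate
23 | (4,5-dimethoxy-7-methylnaphthalen-1-yl)lithium | [Li]c1ccc(OC)c2c(OC)cc(C)cc12 | intermediate
24 | methyl 4,5-dimethoxy-7-methylnaphthalene-1-carboxylate | COC(=O)c1ccc(OC)c2c(OC)cc(C)cc12 | intermediate
25 | lithium 2,2-dibromo-1-(4,5-dimethoxy-7-methylnaphthalen-1-yl)ethenolate | [Li]OC(=C(Br)Br)c1ccc(OC)c2c(OC)cc(C)cc12 | intermediate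
26 | lithium 2-(4,5-dimethoxy-7-methylnaphthalen-1-yl)ethynolate | [Li]OC#Cc1ccc(OC)c2c(OC)cc(C)cc12 | intermediate
27 | [(4,5-dimethoxy-7-methylnaphthalen-1-yl)ethynyloxy]triisopropylsilane | CC(C)[Si](OC#Cc1ccc(OC)c2c(OC)cc(C)cc12)(C(C)C)C(C)C | intermediate
28 | methyl (2S,6R)-2,6-dimethyl-4-(2-oxoethenyl)-3,6-dihydro-2H-pyridine-1-carboxylate (vinylketene) | O=C=CC1=C[C@@H](C)N(C(=O)OC)[C@@H](C)C1 | intermediate
29 | methyl (2S,6R)-4-[3-(4,5-dimethoxy-7-methylnaphthalen-1-yl)-4-oxo-2-(triisopropylsilyloxy)cyclobut-2-en-1-yl]-2,6-dimethyl-3,6-dihydro-2H-pyridine-1-carboxylate (ring CH undefined) | O=C1C(c2ccc(OC)c3c(OC)cc(C)cc23)=C(O[Si](C(C)C)(C(C)C)C(C)C)C1C4=C[C@@H](C)N(C(=O)OC)[C@@H](C)C4 | intermediate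
30 | methyl (2S,6R)-4-[3-(4,5-dimethoxy-7-methylnaphthalen-1-yl)-4-oxo-2-(triisopropylsilyloxy)buta-1,3-dien-1-yl]-2,6-dimethyl-3,6-dihydro-2H-pyridine-1-carboxylate (dienylketene) | O=C=C(c1ccc(OC)c2c(OC)cc(C)cc12)C(O[Si](C(C)C)(C(C)C)C(C)C)=CC3=C[C@@H](C)N(C(=O)OC)[C@@H](C)C3 | intermediate
31 | methyl (1R,3S)-7-(4,5-dimethoxy-7-methylnaphthalen-1-yl)-1,3-dimethyl-8-oxo-6-(triisopropylsilyloxy)-3,4,8,8a-tetrahydroisoquinoline-2(1H)-carboxylate (C8a undefined) | O=C1C(c3ccc(OC)c4c(OC)cc(C)cc34)=C(O[Si](C(C)C)(C(C)C)C(C)C)C=C2C[C@H](C)N(C(=O)OC)[C@H](C)C12 | intermediate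
32 | methyl (1R,3S)-7-(4,5-dimethoxy-7-methylnaphthalen-1-yl)-8-hydroxy-1,3-dimethyl-6-[(triisopropylsilyl)oxy]-3,4-dihydroisoquinoline-2(1H)-carboxylate | CC(C)[Si](Oc1cc2c(c(O)c1-c1ccc(OC)c3c(OC)cc(C)cc13)[C@@H](C)N(C(=O)OC)[C@@H](C)C2)(C(C)C)C(C)C | intermediate
33 | methyl (1R,3S)-7-(4,5-dimethoxy-7-methylnaphthalen-1-yl)-6,8-dihydroxy-1,3-dimethyl-3,4-dihydroisoquinoline-2(1H)-carboxylate | Oc1cc2c(c(O)c1-c1ccc(OC)c3c(OC)cc(C)cc13)[C@@H](C)N(C(=O)OC)[C@@H](C)C2 | intermediate
34 | methyl (1R,3S)-7-(4,5-dimethoxy-7-methylnaphthalen-1-yl)-6,8-dimethoxy-1,3-dimethyl-3,4-dihydroisoquinoline-2(1H)-carboxylate | COc1cc2c(c(OC)c1-c1ccc(OC)c3c(OC)cc(C)cc13)[C@@H](C)N(C(=O)OC)[C@@H](C)C2 | intermediate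
35 | (1R,3S)-7-(4,5-dimethoxy-7-methylnaphthalen-1-yl)-6,8-dimethoxy-1,2,3-trimethyl-1,2,3,4-tetrahydroisoquinoline (ancistrobrevine A) | COc1cc2c(c(OC)c1-c1ccc(OC)c3c(OC)cc(C)cc13)[C@@H](C)N(C)[C@@H](C)C2 | target

**Step count**
Total: 15 steps. Longest linear sequence: 10 steps (steps 6 to 15, from 14 and 15 to 35); the nitrogen-ring branch is 5 steps to 13.

**Steps most likely to fail, with fallbacks**

1. Step 13. The vinylketene may be consumed by dimerisation or stray nucleophiles faster than the hindered, aryl-conjugated ynol ether adds to it, and the naphthyl chromophore may absorb or sensitise so that the cascade stalls before the cyclobutenone. The fallback generates the same ketene without light. It sets out from triflate 8 and returns at 32. Palladium-catalysed coupling of 8 with the Reformatsky reagent BrZnCH2CO2t-Bu (Pd(dba)2, XPhos, THF, 60 °C) should give methyl (2S,6R)-4-(2-tert-butoxy-2-oxoethyl)-2,6-dimethyl-3,6-dihydro-2H-pyridine-1-carboxylate F1. Cleavage with CF3CO2H in CH2Cl2 would give 2-[(2S,6R)-1-(methoxycarbonyl)-2,6-dimethyl-3,6-dihydro-2H-pyridin-4-yl]acetic acid F2, and (COCl)2 with catalytic DMF the acid chloride methyl (2S,6R)-4-(2-chloro-2-oxoethyl)-2,6-dimethyl-3,6-dihydro-2H-pyridine-1-carboxylate F3. Slow addition of the acid chloride to Et3N and 27 in toluene at 80–110 °C should dehydrochlorinate it to vinylketene 28 in the dark, which then follows the same [2+2], ring-opening and electrocyclisation sequence to 32.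

2. Step 3. Discrimination between the enantiotopic α-protons may be insufficient, proton transfer between enolate and ketone during the triflimide quench may erode it, or the sense of induction may be opposite to the one assumed. The fallback takes the absolute configuration from a purchased stereocentre. It does not branch from an intermediate of the route: it replaces compound 1 as the starting point and returns at 8. Commercial (3S)-3-[(tert-butoxycarbonyl)amino]butanoic acid F4 is converted with MeNHOMe·HCl, EDC·HCl and N-methylmorpholine into the Weinreb amide tert-butyl N-[(2S)-4-[methoxy(methyl)amino]-4-oxobutan-2-yl]carbamate F5. Ethynylmagnesium bromide (THF, 0 °C) should give the ynone tert-butyl N-[(2S)-4-oxohex-5-yn-2-yl]carbamate F6. Removal of the carbamate (4 M HCl in dioxane) and 6-endo cyclisation of the amine onto the ynone (K2CO3, MeOH) should give (2S)-2-methyl-2,3-dihydropyridin-4(1H)-one F7. N-Acylation (n-BuLi, THF, −78 °C, ClCO2Me) gives methyl (2S)-2-methyl-4-oxo-3,4-dihydropyridine-1(2H)-carboxylate F8. Copper-mediated addition of MeMgBr as in step 2, with the metal enolate intercepted by the pyridyl triflimide instead of a proton, would then give 8. In this variant the cis relationship comes from the axial conjugate addition and the position of the enol double bond from the addition itself.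

3. Step 12. The 1,2-shift of the electron-rich, peri-hindered naphthyl group in the carbenoid may be slow, the excess alkyllithium may lithiate the ring, or the ynolate may be silylated on carbon instead of oxygen. The fallback makes the ynolate by oxidation of an acetylide. It sets out from bromide 22 and returns at 27. Sonogashira coupling of 22 with ethynyltrimethylsilane (PdCl2(PPh3)2, CuI, Et3N, 70 °C) should give [(4,5-dimethoxy-7-methylnaphthalen-1-yl)ethynyl]trimethylsilane F9. K2CO3 in MeOH removes the silyl group to give 1-ethynyl-4,5-dimethoxy-7-methylnaphthalene F10. Deprotonation with LiHMDS and oxidation of the lithium acetylide with lithium tert-butyl peroxide (t-BuOOH, LiHMDS, THF, −78 → 0 °C) should give ynolate 26, which is silylated on oxygen with i-Pr3SiOTf to give 27.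

**Further compounds**
F1 | step 13 | methyl (2S,6R)-4-(2-tert-butoxy-2-oxoethyl)-2,6-dimethyl-3,6-dihydro-2H-pyridine-1-carboxylate | CC(C)(C)OC(=O)CC1=C[C@@H](C)N(C(=O)OC)[C@@H](C)C1
F2 | step 13 | 2-[(2S,6R)-1-(methoxycarbonyl)-2,6-dimethyl-3,6-dihydro-2H-pyridin-4-yl]acetic acid | OC(=O)CC1=C[C@@H](C)N(C(=O)OC)[C@@H](C)C1
F3 | step 13 | methyl (2S,6R)-4-(2-chloro-2-oxoethyl)-2,6-dimethyl-3,6-dihydro-2H-pyridine-1-carboxylate | ClC(=O)CC1=C[C@@H](C)N(C(=O)OC)[C@@H](C)C1
F4 | step 3 | (3S)-3-[(tert-butoxycarbonyl)amino]butanoic acid (commercial) | C[C@@H](CC(=O)O)NC(=O)OC(C)(C)C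
F5 | step 3 | tert-butyl N-[(2S)-4-[methoxy(methyl)amino]-4-oxobutan-2-yl]carbamate | C[C@@H](CC(=O)N(C)OC)NC(=O)OC(C)(C)C
F6 | step 3 | tert-butyl N-[(2S)-4-oxohex-5-yn-2-yl]carbamate | C[C@@H](CC(=O)C#C)NC(=O)OC(C)(C)C
F7 | step 3 | (2S)-2-methyl-2,3-dihydropyridin-4(1H)-one | C[C@H]1CC(=O)C=CN1
F8 | step 3 | methyl (2S)-2-methyl-4-oxo-3,4-dihydropyridine-1(2H)-carboxylate | C[C@H]1CC(=O)C=CN1C(=O)OC
F9 | step 12 | [(4,5-dimethoxy-7-methylnaphthalen-1-yl)ethynyl]trimethylsilane | C[Si](C)(C)C#Cc1ccc(OC)c2c(OC)cc(C)cc12
F10 | step 12 | 1-ethynyl-4,5-dimethoxy-7-methylnaphthalene | C#Cc1ccc(OC)c2c(OC)cc(C)cc12
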